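**Retrosynthetic overview** (germacranolide numbering: C1 ring ketone, C2/C3 the two CH2 groups, C4(Me)/C5 epoxide, C6 lactone O-carbon, C7 ring-fusion CH, C8 ester carbinol, C9 CH2, C10 C(Me)OAc, C11/C12 lactone α-carbon/carbonyl, C13 CH2OAc)
1. The strategy rests on the C1 carbonyl of the ten-membered carbocycle (C1–C10), flanked by quaternary C10 and the plain C2 methylene: C1–C2 is cut into a C1 S-2-pyridyl thioester and a C2 primary iodide, joined last by nickel/zirconium/zinc reductive ketone formation.
2. Seco-compound 29 ⇐ cis-fused α-methylene-γ-lactone 22 (C13 borylation–oxidation sets C11; PMB ether → iodide at C2; allyl ester → thioester at C1).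
3. 22 ⇐ zinc Barbier lactone annulation (C6–C7 and O6–C12 bonds) of epoxy aldehyde 6 with allylic bromide 19.
4. 6 ⇐ Sharpless epoxidation of the (Z)-allylic alcohol from 4-methyl-5,6-dihydro-2H-pyran-2-one; 19 ⇐ (R)-citramalic acid (C10), Corey–Bakshi–Shibata reduction (C8), Morita–Baylis–Hillman reaction with methyl acrylate (C11–C13), SN2′ bromination.
5. Ring order: epoxide (step 3) → γ-lactone (step 13) → ten-membered carbocycle (step 20); then C8 desilylation and methacryloylation.

Key step: step 20

Assumption: the allylzinc reagent from 19 is attacked at C7 in the conformer with C8–H eclipsing C7=C11 (A(1,3) strain) and anti to the C8–C9 bond (silyloxy group outside), the sense that is matched with the Felkin–Anh face of aldehyde 6.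

Step 1
Reactants: 1 4-methyl-5,6-dihydro-2H-pyran-2-one
Product: 3 (2Z)-5-[(4-methoxybenzyl)oxy]-3-methylpent-2-enoic acid, via potassium (2Z)-5-hydroxy-3-methylpent-2-enoate 2 (not isolated)
Conditions: KOH (powdered, excess), toluene, reflux; then 4-methoxybenzyl chloride, reflux; H2O, then HCl to pH 3
Reagents that add atoms: potassium hydroxide [K+].[OH-]; 4-methoxybenzyl chloride COc1ccc(CCl)cc1
Why: Saponification opens the lactone with the ring (Z) geometry kept and the alkoxide undergoes Williamson etherification, any PMB ester or re-closed lactone being returned to the carboxylate by the excess KOH.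

Step 2
Reactants: 3 (2Z)-5-[(4-methoxybenzyl)oxy]-3-methylpent-2-enoic acid
Product: 4 (2Z)-5-[(4-methoxybenzyl)oxy]-3-methylpent-2-en-1-ol
Conditions: LiAlH4, Et2O, 0 °C
Reagents that add atoms: none
Why: Hydride reduction of the acid to the primary allylic alcohol; the β,β-disubstituted enoate resists conjugate reduction and the Z alkene is untouched.

Step 3
Reactants: 4 (2Z)-5-[(4-methoxybenzyl)oxy]-3-methylpent-2-en-1-ol
Product: 5 [(2S,3R)-3-{2-[(4-methoxybenzyl)oxy]ethyl}-3-methyloxiran-2-yl]methanol
Conditions: Ti(OiPr)4 (cat.), L-(+)-diethyl tartrate (cat.), tBuOOH, 4 Å MS, CH2Cl2, −20 °C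
Reagents that add atoms: tert-butyl hydroperoxide CC(C)(C)OO
Why: Sharpless asymmetric epoxidation; with L-(+)-tartrate this nerol-type (Z)-allylic alcohol should give the (2S,3R)-epoxy alcohol, which sets C4 (R) and C5 (S), the cis relation of C3 and C6 coming from the Z alkene.

Step 4
Reactants: 5 [(2S,3R)-3-{2-[(4-methoxybenzyl)oxy]ethyl}-3-methyloxiran-2-yl]methanol
Product: 6 (2R,3R)-3-{2-[(4-methoxybenzyl)oxy]ethyl}-3-methyloxirane-2-carbaldehyde
Conditions: TEMPO (cat.), PhI(OAc)2, CH2Cl2, rt; used at once
Reagents that add atoms: none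
Why: TEMPO-catalysed oxidation stops at the aldehyde under nearly neutral conditions that leave the epoxide and C5 intact.

Step 5
Reactants: 7 (R)-citramalic acid
Product: 8 [(4R)-2,2,4-trimethyl-5-oxo-1,3-dioxolan-4-yl]acetic acid
Conditions: 2,2-dimethoxypropane, p-TsOH (cat.), rt
Reagents that add atoms: 2,2-dimethoxypropane COC(C)(C)OC
Why: Acid-catalysed acetalisation engages only the α-hydroxy acid as the five-membered dioxolanone, which differentiates the C1 and C8 carboxyl groups without touching C10.

Step 6
Reactants: 8 [(4R)-2,2,4-trimethyl-5-oxo-1,3-dioxolan-4-yl]acetic acid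
Product: 10 (3R)-3-acetoxy-3-methyl-4-oxo-4-(prop-2-en-1-yloxy)butanoic acid, via potassium salt of the hydroxy allyl ester 9 (not isolated)
Conditions: allyl alcohol, K2CO3 (1.1 equiv), rt; evaporate; Ac2O, pyridine, DMAP (cat.), 40 °C; aqueous work-up at pH 3
Reagents that add atoms: allyl alcohol C=CCO; acetic anhydride CC(=O)OC(C)=O
Why: Alkoxide acyl substitution on the activated dioxolanone gives the C1 allyl ester with loss of acetone, and DMAP-catalysed acetylation caps the tertiary C10 hydroxyl (the mixed anhydride at C8 is hydrolysed on work-up); quaternary C10 cannot epimerise.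

Step 7
Reactants: 10 (3R)-3-acetoxy-3-methyl-4-oxo-4-(prop-2-en-1-yloxy)butanoic acid
Product: 12 allyl (2R)-2-acetoxy-2,6-dimethyl-4-oxohept-5-enoate, via acid chloride 11 (not isolated)
Conditions: (COCl)2, DMF (cat.), CH2Cl2, 0 °C → rt; evaporate; Me2C=CHMgBr, CuI (10 mol %), THF, −78 °C
Reagents that add atoms: (2-methylprop-1-en-1-yl)magnesium bromide CC(C)=C[Mg]Br; oxalyl chloride O=C(Cl)C(=O)Cl (chlorine in 11 only)
Why: Acid chloride formation and copper-catalysed acylation of the alkenyl Grignard reagent (ketone synthesis) at −78 °C, where the acid chloride reacts far faster than the allyl ester, the acetate or the product enone.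

Step 8
Reactants: 12 allyl (2R)-2-acetoxy-2,6-dimethyl-4-oxohept-5-enoate
Product: 13 allyl (2R,4S)-2-acetoxy-4-hydroxy-2,6-dimethylhept-5-enoate
Conditions: (R)-2-methyl-CBS-oxazaborolidine (20 mol %), catecholborane, toluene, −78 °C
Reagents that add atoms: none
Why: Corey–Bakshi–Shibata reduction; with the (R)-catalyst and the alkenyl group as the larger substituent, hydride should be delivered to the face giving the (4S)-alcohol, i.e. C8 (S), and catecholborane at −78 °C leaves both alkenes alone.

Step 9
Reactants: 13 allyl (2R,4S)-2-acetoxy-4-hydroxy-2,6-dimethylhept-5-enoate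
Product: 14 allyl (2R,4S)-2-acetoxy-4-[(tert-butyldimethylsilyl)oxy]-2,6-dimethylhept-5-enoate
Conditions: TBSOTf, 2,6-lutidine, CH2Cl2, −78 °C
Reagents that add atoms: tert-butyldimethylsilyl triflate CC(C)(C)[Si](C)(C)OS(=O)(=O)C(F)(F)F
Why: Silylation with the silyl triflate and a non-nucleophilic base, done at once so that neither acetyl migration from O10 nor lactonisation onto C1 can occur.

Step 10
Reactants: 14 allyl (2R,4S)-2-acetoxy-4-[(tert-butyldimethylsilyl)oxy]-2,6-dimethylhept-5-enoate
Product: 16 allyl (2R,4S)-2-acetoxy-4-[(tert-butyldimethylsilyl)oxy]-2-methyl-5-oxopentanoate, via secondary ozonide 15 (not isolated)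
Conditions: O3, CH2Cl2, pyridine, Sudan Red 7B, −78 °C; then Me2S
Reagents that add atoms: ozone [O-][O+]=O
Why: Chemoselective ozonolysis; the electron-rich trisubstituted alkene is cleaved well before the acyloxy-deactivated terminal alkene of the allyl ester (dye end point), and reduction gives the α-silyloxy aldehyde whose carbonyl carbon is C7.

Step 11
Reactants: 16 allyl (2R,4S)-2-acetoxy-4-[(tert-butyldimethylsilyl)oxy]-2-methyl-5-oxopentanoate; 17 methyl acrylate
Product: 18 1-allyl 7-methyl (2R,4S)-2-acetoxy-4-[(tert-butyldimethylsilyl)oxy]-5-hydroxy-2-methyl-6-methylideneheptanedioate (both C5 epimers)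
Conditions: methyl acrylate (neat, excess), DABCO (0.5 equiv), rt
Reagents that add atoms: none
Why: Morita–Baylis–Hillman reaction of the activated α-silyloxy aldehyde builds C11–C13 onto C7; the new carbinol centre forms as a mixture, which does not matter because C7 becomes sp2 in the next step.

Step 12
Reactants: 18 1-allyl 7-methyl (2R,4S)-2-acetoxy-4-[(tert-butyldimethylsilyl)oxy]-5-hydroxy-2-methyl-6-methylideneheptanedioate
Product: 19 7-allyl 1-methyl (2Z,4S,6R)-6-acetoxy-2-(bromomethyl)-4-[(tert-butyldimethylsilyl)oxy]-6-methylhept-2-enedioate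
Conditions: NBS, Me2S, CH2Cl2, 0 °C → rt
Reagents that add atoms: N-bromosuccinimide O=C1CCC(=O)N1Br
Why: SN2′ allylic transposition of the Baylis–Hillman alcohol through its alkoxysulfonium salt gives the primary allylic bromide with the favoured alkene geometry (ester trans to C8, 2Z), C8 being untouched.

Step 13
Reactants: 6 (2R,3R)-3-{2-[(4-methoxybenzyl)oxy]ethyl}-3-methyloxirane-2-carbaldehyde; 19 7-allyl 1-methyl (2Z,4S,6R)-6-acetoxy-2-(bromomethyl)-4-[(tert-butyldimethylsilyl)oxy]-6-methylhept-2-enedioate
Product: 22 cis-fused α-methylene-γ-lactone (C6 and C7 as in the target; epoxide side chain with C2–OPMB on C6; C8-silyloxy C10-acetoxy allyl ester chain on C7), via allylzinc bromide 20 (not isolated), via open-chain bromozinc alkoxide 21 (not isolated)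
Conditions: Zn dust (TMSCl-activated), THF, 0 °C → 40 °C; sat. aq. NH4Cl
Reagents that add atoms: zinc [Zn] (in 20 and 21 only)
Why: Barbier-type allylzinc addition and lactonisation; the (Z)-allylzinc adds through C7 in a closed chair transition state to give the syn adduct, whose zinc alkoxide closes onto the methyl ester as the cis-lactone, C6 being set by the α-epoxy aldehyde (Felkin–Anh sense, attack anti to C4 with the epoxide C–O anti to C=O) and C7 by the C8 stereocentre of the reagent (C8–H in plane, attack anti to C9).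

Step 14
Reactants: 22 cis-fused α-methylene-γ-lactone
Product: 24 C13 primary alcohol of the all-cis lactone (11R), via C13 pinacol boronate 23 (not isolated)
Conditions: CuCl (5 mol %), DPEphos (5 mol %), NaOtBu (10 mol %), B2pin2, MeOH (2 equiv), THF, 0 °C; then NaBO3·4H2O, THF–H2O, 0 °C → rt
Reagents that add atoms: bis(pinacolato)diboron CC1(C)OB(OC1(C)C)B1OC(C)(C)C(C)(C)O1 (boron in 23 only); sodium perborate [Na+].[O-]OB=O
Why: Copper-catalysed conjugate borylation then C–B oxidation; boron adds to C13 and methanol protonates the copper enolate at C11 from the face opposite the cis C6 and C7 substituents, which should give the all-cis lactone, and perborate oxidises the C–B bond without disturbing the epoxide.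

Step 15
Reactants: 24 C13 primary alcohol
Product: 25 C13 acetate (lactone with C2–OPMB, C8–OTBS, C10–OAc, C1 allyl ester)
Conditions: Ac2O, pyridine, DMAP (cat.), CH2Cl2, 0 °C
Reagents that add atoms: acetic anhydride CC(=O)OC(C)=O
Why: DMAP-catalysed acetylation of the primary alcohol under weakly basic conditions that neither epimerise C11 nor eliminate the β-oxygen.

Step 16
Reactants: 25 C13 acetate
Product: 26 C2 primary alcohol
Conditions: DDQ, CH2Cl2–pH 7 buffer, 0 °C
Reagents that add atoms: none
Why: Oxidative cleavage of the p-methoxybenzyl ether (benzylic hydride abstraction, hydrolysis of the oxocarbenium ion) under buffered conditions that spare the epoxide, silyl ether, acetates and allyl ester.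

Step 17
Reactants: 26 C2 primary alcohol
Product: 27 C2 primary iodide (allyl ester)
Conditions: I2, PPh3, imidazole, CH2Cl2, 0 °C, dark
Reagents that add atoms: iodine II
Why: Appel-type iodination; SN2 displacement of the alkoxyphosphonium at primary C2, buffered so that the neighbouring epoxide is not opened.

Step 18
Reactants: 27 C2 primary iodide (allyl ester)
Product: 28 iodo carboxylic acid (free C1 acid)
Conditions: Pd(PPh3)4 (5 mol %), PhSiH3, CH2Cl2, rt
Reagents that add atoms: none
Why: Palladium-catalysed deallylation (π-allyl formation, hydride transfer from the silane) frees the C1 acid under neutral conditions in which oxidative addition of zerovalent palladium to the unactivated alkyl iodide is slow.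

Step 19
Reactants: 28 iodo carboxylic acid
Product: 29 iodo S-2-pyridyl thioester (seco-precursor)
Conditions: 2,2′-dipyridyl disulfide, PPh3, CH2Cl2, rt
Reagents that add atoms: 2,2′-dipyridyl disulfide c1ccc(SSc2ccccn2)nc1
Why: Mukaiyama redox condensation converts the hindered acid into the thioester without base, so the iodide, the epoxide and C11 are untouched.

Step 20
Reactants: 29 iodo S-2-pyridyl thioester
Product: 30 8-O-silyl ten-membered ketone (target lacking only the methacrylate)
Conditions: NiBr2(dtbbpy) (30 mol %), Cp2ZrCl2 (promoter), Zn dust (excess), DMI–EtOAc, rt, syringe-pump addition of 29 to about 2 mM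
Reagents that add atoms: none
Why: Zinc reduces NiBr2(dtbbpy) to zerovalent nickel, which inserts into the C1–S bond to give an acyl–nickel species while the C2 iodide becomes a primary alkyl radical that is captured at nickel, and reductive elimination forms C1–C2 at the ketone oxidation level; Cp2ZrCl2 activates the pyridyl thioester and speeds this acyl transfer. The closest known reaction type is the nickel/zirconium-mediated one-pot ketone synthesis from alkyl iodides and S-2-pyridyl thioesters, which is also used to close macrocyclic ketones. The ten-membered carbocycle (C1–C10) is closed end to end by this intramolecular acyl–alkyl cross-electrophile coupling. No stereocentre is formed, and the seven already present meet neither base nor an enolate (C10 is quaternary). The step needs chemoselectivity, not stereoselectivity: slow addition at high dilution lets ring closure beat iodide reduction and dimerisation, the lack of hydrogen on C10 and the fast zirconium-assisted capture disfavour CO loss from the hindered acyl–nickel, and the C2 radical is separated from the epoxide by C3 so it cannot open it.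

Step 21
Reactants: 30 8-O-silyl ten-membered ketone
Product: 31 C8 secondary alcohol of the macrocycle
Conditions: HF·pyridine, pyridine, THF, 0 °C → rt
Reagents that add atoms: none
Why: Fluoride cleavage of the secondary silyl ether with pyridine-buffered HF·pyridine, mild enough for the epoxide, the α-acetoxy ketone and the acetates.

Step 22
Reactants: 31 C8 secondary alcohol of the macrocycle
Product: 32 CNP0166747.1 (target)
Conditions: methacrylic anhydride, DMAP, iPr2NEt, CH2Cl2, 0 °C
Reagents that add atoms: methacrylic anhydride C=C(C)C(=O)OC(=O)C(C)=C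
Why: DMAP-catalysed acylation of the C8 alcohol with retention, run cold with a hindered amine to avoid translactonisation to O8 and β-elimination of the C13 acetate.

**Compound list**
1 | 4-methyl-5,6-dihydro-2H-pyran-2-one | CC1=CC(=O)OCC1 | starting material
2 | potassium (2Z)-5-hydroxy-3-methylpent-2-enoate | C/C(CCO)=C/C(=O)[O-].[K+] | intermediate (not isolated)
3 | (2Z)-5-[(4-methoxybenzyl)oxy]-3-methylpent-2-enoic acid | C/C(CCOCc1ccc(OC)cc1)=C/C(=O)O | intermediate
4 | (2Z)-5-[(4-methoxybenzyl)oxy]-3-methylpent-2-en-1-ol | C/C(CCOCc1ccc(OC)cc1)=C/CO | intermediate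
5 | [(2S,3R)-3-{2-[(4-methoxybenzyl)oxy]ethyl}-3-methyloxiran-2-yl]methanol | COc1ccc(COCC[C@@]2(C)O[C@H]2CO)cc1 | intermediate
6 | (2R,3R)-3-{2-[(4-methoxybenzyl)oxy]ethyl}-3-methyloxirane-2-carbaldehyde | COc1ccc(COCC[C@@]2(C)O[C@H]2C=O)cc1 | intermediate
7 | (R)-citramalic acid | C[C@@](O)(CC(=O)O)C(=O)O | starting material
8 | [(4R)-2,2,4-trimethyl-5-oxo-1,3-dioxolan-4-yl]acetic acid | C[C@]1(CC(=O)O)OC(C)(C)OC1=O | intermediate
9 | potassium (3R)-3-hydroxy-3-methyl-4-oxo-4-(prop-2-en-1-yloxy)butanoate | [K+].[O-]C(=O)C[C@@](C)(O)C(=O)OCC=C | intermediate (not isolated)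
10 | (3R)-3-acetoxy-3-methyl-4-oxo-4-(prop-2-en-1-yloxy)butanoic acid | OC(=O)C[C@@](C)(OC(C)=O)C(=O)OCC=C | intermediate
11 | allyl (2R)-2-acetoxy-4-chloro-2-methyl-4-oxobutanoate | ClC(=O)C[C@@](C)(OC(C)=O)C(=O)OCC=C | intermediate (not isolated)
12 | allyl (2R)-2-acetoxy-2,6-dimethyl-4-oxohept-5-enoate | CC(C)=CC(=O)C[C@@](C)(OC(C)=O)C(=O)OCC=C | intermediate
13 | allyl (2R,4S)-2-acetoxy-4-hydroxy-2,6-dimethylhept-5-enoate | CC(C)=C[C@@H](O)C[C@@](C)(OC(C)=O)C(=O)OCC=C | intermediate
14 | allyl (2R,4S)-2-acetoxy-4-[(tert-butyldimethylsilyl)oxy]-2,6-dimethylhept-5-enoate | CC(C)=C[C@@H](O[Si](C)(C)C(C)(C)C)C[C@@](C)(OC(C)=O)C(=O)OCC=C | intermediate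
15 | secondary ozonide of 14 (1,2,4-trioxolane at C7) | CC1(C)OOC(O1)[C@@H](O[Si](C)(C)C(C)(C)C)C[C@@](C)(OC(C)=O)C(=O)OCC=C | intermediate (not isolated)
16 | allyl (2R,4S)-2-acetoxy-4-[(tert-butyldimethylsilyl)oxy]-2-methyl-5-oxopentanoate | O=C[C@@H](O[Si](C)(C)C(C)(C)C)C[C@@](C)(OC(C)=O)C(=O)OCC=C | intermediate
17 | methyl acrylate | C=CC(=O)OC | starting material
18 | Baylis–Hillman alcohol (C7 epimers) | COC(=O)C(=C)C(O)[C@@H](O[Si](C)(C)C(C)(C)C)C[C@@](C)(OC(C)=O)C(=O)OCC=C | intermediate
19 | 7-allyl 1-methyl (2Z,4S,6R)-6-acetoxy-2-(bromomethyl)-4-[(tert-butyldimethylsilyl)oxy]-6-methylhept-2-enedioate | COC(=O)/C(CBr)=C/[C@@H](O[Si](C)(C)C(C)(C)C)C[C@@](C)(OC(C)=O)C(=O)OCC=C | intermediate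
20 | allylzinc bromide from 19 | COC(=O)/C(C[Zn]Br)=C/[C@@H](O[Si](C)(C)C(C)(C)C)C[C@@](C)(OC(C)=O)C(=O)OCC=C | intermediate (not isolated)
21 | open-chain bromozinc alkoxide (syn adduct) | COc1ccc(COCC[C@@]2(C)O[C@H]2[C@@H](O[Zn]Br)[C@H]([C@@H](O[Si](C)(C)C(C)(C)C)C[C@@](C)(OC(C)=O)C(=O)OCC=C)C(=C)C(=O)OC)cc1 | intermediate (not isolated)
22 | cis-fused α-methylene-γ-lactone | COc1ccc(COCC[C@@]2(C)O[C@H]2[C@H]2OC(=O)C(=C)[C@H]2[C@@H](O[Si](C)(C)C(C)(C)C)C[C@@](C)(OC(C)=O)C(=O)OCC=C)cc1 | intermediate
23 | C13 pinacol boronate of the all-cis lactone | COc1ccc(COCC[C@@]2(C)O[C@H]2[C@H]2OC(=O)[C@@H](CB3OC(C)(C)C(C)(C)O3)[C@H]2[C@@H](O[Si](C)(C)C(C)(C)C)C[C@@](C)(OC(C)=O)C(=O)OCC=C)cc1 | intermediate (not isolated)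
24 | C13 primary alcohol | COc1ccc(COCC[C@@]2(C)O[C@H]2[C@H]2OC(=O)[C@@H](CO)[C@H]2[C@@H](O[Si](C)(C)C(C)(C)C)C[C@@](C)(OC(C)=O)C(=O)OCC=C)cc1 | intermediate
25 | C13 acetate | COc1ccc(COCC[C@@]2(C)O[C@H]2[C@H]2OC(=O)[C@@H](COC(C)=O)[C@H]2[C@@H](O[Si](C)(C)C(C)(C)C)C[C@@](C)(OC(C)=O)C(=O)OCC=C)cc1 | intermediate
26 | C2 primary alcohol | OCC[C@@]1(C)O[C@H]1[C@H]1OC(=O)[C@@H](COC(C)=O)[C@H]1[C@@H](O[Si](C)(C)C(C)(C)C)C[C@@](C)(OC(C)=O)C(=O)OCC=C | intermediate
27 | C2 primary iodide, allyl ester | ICC[C@@]1(C)O[C@H]1[C@H]1OC(=O)[C@@H](COC(C)=O)[C@H]1[C@@H](O[Si](C)(C)C(C)(C)C)C[C@@](C)(OC(C)=O)C(=O)OCC=C | intermediate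
28 | iodo carboxylic acid | ICC[C@@]1(C)O[C@H]1[C@H]1OC(=O)[C@@H](COC(C)=O)[C@H]1[C@@H](O[Si](C)(C)C(C)(C)C)C[C@@](C)(OC(C)=O)C(=O)O | intermediate
29 | iodo S-2-pyridyl thioester (key-step precursor) | ICC[C@@]1(C)O[C@H]1[C@H]1OC(=O)[C@@H](COC(C)=O)[C@H]1[C@@H](O[Si](C)(C)C(C)(C)C)C[C@@](C)(OC(C)=O)C(=O)Sc1ccccn1 | intermediate
30 | 8-O-silyl ten-membered ketone (key-step product) | CC(C)(C)[Si](C)(C)O[C@H]1C[C@@](C)(OC(C)=O)C(=O)CC[C@@]2(C)O[C@H]2[C@H]2OC(=O)[C@@H](COC(C)=O)[C@H]21 | intermediate
31 | C8 alcohol of the macrocycle | O[C@H]1C[C@@](C)(OC(C)=O)C(=O)CC[C@@]2(C)O[C@H]2[C@H]2OC(=O)[C@@H](COC(C)=O)[C@H]21 | intermediate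
32 | CNP0166747.1 | C=C(C)C(=O)O[C@H]1C[C@@](C)(OC(C)=O)C(=O)CC[C@@]2(C)O[C@H]2[C@H]2OC(=O)[C@@H](COC(C)=O)[C@H]21 | target

**Step count:** 22 steps in total; longest linear sequence 18 steps (steps 5–22, from (R)-citramalic acid).

**Steps most likely to fail**

Step 20. The C–I bond may be reduced, or ketone formation between molecules may outpace closure of the strained ten-membered ring; the hindered acyl–nickel next to C10 may lose CO; the zirconium promoter may open the epoxide. The fallback sets out from 29: the iodide is inserted with Zn–Cu couple in DMA–toluene at rt to give the alkylzinc iodide F1, and this preformed organozinc is acylated by its own thioester under PdCl2(PPh3)2 catalysis at high dilution (polar palladium-catalysed thioester–organozinc ketone coupling in place of the radical cross-electrophile coupling). It comes back to the route at 30.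

Step 13. Facial selectivity at C7 may be poor if the aldehyde and the C8 stereocentre of the reagent are not matched as assumed; the allylzinc may lose its Z geometry and give the trans-lactone; zinc halide may open the epoxide. The fallback sets out from 19: palladium-catalysed borylation (B2pin2, Pd2(dba)3, toluene, 50 °C) gives the pinacol allylboronate F2, which adds to 6 in toluene at 80 °C through a closed six-membered allylboration transition state with no Lewis acidic metal halide present. The borate ester of the syn adduct F3 lactonises on heating and the route is rejoined at 22.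

Step 11. The amine-catalysed coupling is slow, and the α-silyloxy aldehyde may epimerise at C8 before it reacts. The fallback sets out from 16: methyl propiolate is hydroaluminated with iBu2AlH–HMPA (THF, 0 °C) to the α-(methoxycarbonyl)vinylalane F4, which adds to the aldehyde within minutes at 0 °C without any amine. Aqueous work-up returns to the route at 18.

**Further compounds**
F1 | step 20 | alkylzinc iodide of the seco-thioester | I[Zn]CC[C@@]1(C)O[C@H]1[C@H]1OC(=O)[C@@H](COC(C)=O)[C@H]1[C@@H](O[Si](C)(C)C(C)(C)C)C[C@@](C)(OC(C)=O)C(=O)Sc1ccccn1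
F2 | step 13 | pinacol allylboronate from 19 | COC(=O)/C(CB1OC(C)(C)C(C)(C)O1)=C/[C@@H](O[Si](C)(C)C(C)(C)C)C[C@@](C)(OC(C)=O)C(=O)OCC=C
F3 | step 13 | borate ester of the open-chain syn adduct | COc1ccc(COCC[C@@]2(C)O[C@H]2[C@@H](OB3OC(C)(C)C(C)(C)O3)[C@H]([C@@H](O[Si](C)(C)C(C)(C)C)C[C@@](C)(OC(C)=O)C(=O)OCC=C)C(=C)C(=O)OC)cc1
F4 | step 11 | methyl 2-[bis(2-methylpropyl)alumanyl]prop-2-enoate | C=C(C(=O)OC)[Al](CC(C)C)CC(C)C
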